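**Retrosynthetic overview**
1. The target should come from the C1 ketone by reagent-controlled reduction. The C10=C14 methylene is unmasked by loss of acetic acid from a C14 acetate, and the C7=C11 butenolide alkene by dehydration of a C11 carbinol.
2. C14 is delivered to C10 from the C8 oxygen (silicon tether, then C–Si oxidation). C11–C13 come from an aldol at C7 of the C6 enone with a silyloxypyruvate, followed by C6 reduction and lactonisation.
3. The two ring ketones are told apart by the C8 hydroxyl, which can ketalise only C1 (five-membered bridge over C9–C10). C3=C4 is then moved into conjugation with C6.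
4. The strategy rests on this feature: the oxygen-bearing carbons C1 and C6 lie 1,6 across the ten-membered ring, so they are the two ends of the C1=C6 fusion alkene of a hexahydronaphthalene. Ring A is C1–C6 with C15 on C4 and the cis C3=C4 alkene; ring B is C6–C10/C1 with the C8 oxygen. The bicycle comes from Birch reduction of 2-methoxy-7-methylnaphthalene.
5. Ring order: arene rings A and B, then the ten-membered carbocycle by cleavage of their shared bond, a temporary C1–O–C8 bridge, the γ-lactone, a temporary siloxane ring, and last the butenolide.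

Key step: step 7

Remark on numbering: C1–C15 are the germacrane numbers of the target throughout; for the oxygen-bridged ketals they coincide with the numbering of 11-oxabicyclo[6.2.1]undecane.
Assumption: a commercial ketoreductase panel contains an (S)-selective enzyme for ketone 6. The centres C10 and C11, which later become sp2, are carried as epimer mixtures, and C7 is drawn as expected from the aldol.

**Step 1**
Reactants: 1 7-methoxy-2-naphthol
Product: 2 7-methoxynaphthalen-2-yl trifluoromethanesulfonate
Conditions: Tf2O, pyridine, CH2Cl2, 0 °C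
Reagents that add atoms: triflic anhydride, O=S(=O)(OS(=O)(=O)C(F)(F)F)C(F)(F)F
Why: O-sulfonylation of the phenol turns the C–O bond at the future C4 into a cross-coupling handle while the methyl ether stays inert.

**Step 2**
Reactants: 2 7-methoxynaphthalen-2-yl trifluoromethanesulfonate; 3 trimethylboroxine
Product: 4 2-methoxy-7-methylnaphthalene
Conditions: Pd(PPh3)4 (5 mol %), K2CO3, 1,4-dioxane, 100 °C
Reagents that add atoms: none
Why: Suzuki–Miyaura coupling, in which zerovalent palladium inserts into the aryl triflate and the boroxine transfers the methyl group that becomes C15.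

**Step 3**
Reactants: 4 2-methoxy-7-methylnaphthalene
Product: 5 2-methoxy-7-methyl-1,4,5,8-tetrahydronaphthalene
Conditions: Li (excess), NH3(l), THF, t-BuOH, −78 to −33 °C; then NH4Cl
Reagents that add atoms: none
Why: Birch reduction puts two electrons and two protons on the unsubstituted para positions of each ring, so the methoxy carbon, the methyl carbon and the ring fusion stay sp2, and t-BuOH suppresses amide-induced isomerisation.

**Step 4**
Reactants: 5 2-methoxy-7-methyl-1,4,5,8-tetrahydronaphthalene
Product: 6 7-methyl-3,4,5,8-tetrahydronaphthalen-2(1H)-one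
Conditions: oxalic acid, H2O, MeOH/THF, rt
Reagents that add atoms: water, O
Why: Enol ether hydrolysis (C-protonation, hemiketal collapse) with a weak acid should stop at the β,γ-unsaturated ketone and leave the fusion alkene out of conjugation.

**Step 5**
Reactants: 6 7-methyl-3,4,5,8-tetrahydronaphthalen-2(1H)-one
Product: 7 (S)-7-methyl-1,2,3,4,5,8-hexahydronaphthalen-2-ol
Conditions: (S)-selective ketoreductase, NADP+ (cat.), i-PrOH, phosphate buffer pH 7, 30 °C
Reagents that add atoms: none
Why: Biocatalytic ketone reduction in which the enzyme tells the allylic CH2 flank from the CH2CH2 flank, as in 2-tetralone reductions, and delivers hydride to one face to set C8 as S.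

**Step 6**
Reactants: 7 (S)-7-methyl-1,2,3,4,5,8-hexahydronaphthalen-2-ol
Product: 8 (S)-tert-butyldimethyl[(7-methyl-1,2,3,4,5,8-hexahydronaphthalen-2-yl)oxy]silane
Conditions: TBSCl, imidazole, DMF, rt
Reagents that add atoms: tert-butyldimethylsilyl chloride, CC(C)(C)[Si](C)(C)Cl
Why: Silyl ether formation protects the C8 hydroxyl so that it cannot trap ozonolysis intermediates.

**Step 7**
Reactants: 8 (S)-tert-butyldimethyl[(7-methyl-1,2,3,4,5,8-hexahydronaphthalen-2-yl)oxy]silane
Product: 9 (8S,3Z)-8-(tert-butyldimethylsilyloxy)-4-methylcyclodec-3-ene-1,6-dione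
Conditions: O3 (1.0 equiv, titrated), CH2Cl2/MeOH, NaHCO3, −78 °C; then Me2S, −78 °C to rt
Reagents that add atoms: ozone, [O-][O+]=O
Why: Ozone adds as a 1,3-dipole to the most electron-rich, tetrasubstituted C1=C6 alkene; the primary ozonide splits into a ketone and a carbonyl oxide, methanol traps the latter as a methoxy hydroperoxide and Me2S reduces it, so both fusion carbons end as ketones. This is ozonolysis with reductive work-up, the reaction type known for the central alkene of 1,4,5,8-tetrahydronaphthalenes and for tetrasubstituted over trisubstituted alkenes in skipped dienes. The ten-membered ring is not closed by bond formation: cleaving the bond shared by rings A and B merges the two six-membered rings into the cyclodecene, so there is no medium-ring cyclisation to pay for. No stereocentre is formed, C8 is untouched and C3=C4 keeps the cis geometry imposed by ring A. The step needs selectivity for the tetrasubstituted over the trisubstituted alkene, which rests on the higher nucleophilicity of the fusion alkene and on exactly one equivalent of ozone at −78 °C. The silyl ether keeps O8 away from the carbonyl oxide and the buffer should prevent transannular aldolisation of the 1,6-diketone.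

**Step 8**
Reactants: 9 (8S,3Z)-8-(tert-butyldimethylsilyloxy)-4-methylcyclodec-3-ene-1,6-dione
Product: 11 (8S,3Z)-1-methoxy-4-methyl-11-oxabicyclo[6.2.1]undec-3-en-6-one (C1 methyl ketal whose second oxygen is O8), via hydroxy dione 10 (not isolated)
Conditions: AcCl (cat., HCl in situ), MeOH, 0 °C to rt
Reagents that add atoms: methanol, CO
Why: Acid methanolysis of the silyl ether followed by ketalisation, in which the freed C8 hydroxyl can reach only the C1 carbonyl (five-membered ring through C9–C10, as in natural 3,10-epoxygermacranolide hemiketals) and methanol caps the hemiketal; this masks C1 and O8, leaves C6 free and fixes the new C1 centre through the cis bridge.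

**Step 9**
Reactants: 11 (8S,3Z)-1-methoxy-4-methyl-11-oxabicyclo[6.2.1]undec-3-en-6-one
Product: 12 (8S,4Z)-1-methoxy-4-methyl-11-oxabicyclo[6.2.1]undec-4-en-6-one
Conditions: DBU (0.2 equiv), toluene, 0 °C to rt
Reagents that add atoms: none
Why: Base-mediated β,γ to α,β isomerisation through the C5 dienolate with γ-protonation at C3; C6 is now the only carbonyl, so only the C4=C5 enone can form, and the nine-membered oxacycle keeps the alkene cis (Z).

**Step 10**
Reactants: 13 ethyl 2-(hydroxymethyl)acrylate
Product: 14 ethyl 2-[(tert-butyldiphenylsilyloxy)methyl]acrylate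
Conditions: TBDPSCl, imidazole, CH2Cl2, 0 °C to rt
Reagents that add atoms: tert-butyldiphenylsilyl chloride, CC(C)(C)[Si](Cl)(c1ccccc1)c1ccccc1
Why: Silyl ether formation gives the future C13 oxygen an acid- and base-stable protecting group.

**Step 11**
Reactants: 14 ethyl 2-[(tert-butyldiphenylsilyloxy)methyl]acrylate
Product: 15 ethyl 3-(tert-butyldiphenylsilyloxy)-2-oxopropanoate
Conditions: O3, CH2Cl2, −78 °C; then Me2S
Reagents that add atoms: ozone, [O-][O+]=O
Why: Ozonolysis of the 1,1-disubstituted alkene with reductive work-up gives the α-keto ester that carries C11, C12 and C13.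

**Step 12**
Reactants: 12 (8S,4Z)-1-methoxy-4-methyl-11-oxabicyclo[6.2.1]undec-4-en-6-one; 15 ethyl 3-(tert-butyldiphenylsilyloxy)-2-oxopropanoate
Product: 16 ethyl 3-(tert-butyldiphenylsilyloxy)-2-hydroxy-2-[(8S,4Z)-1-methoxy-4-methyl-6-oxo-11-oxabicyclo[6.2.1]undec-4-en-7-yl]propanoate (C11 epimers)
Conditions: LiN(i-Pr)2, THF, −78 °C; then 15, −78 °C; AcOH quench
Reagents that add atoms: none
Why: Kinetic α'-deprotonation of the enone at C7 and aldol addition to the ketone carbonyl of the α-keto ester; the electrophile is expected to enter anti to the C8–C9 bond, C11 forms as a mixture that is erased later, and the ketal oxygen on C8 is a poor leaving group at −78 °C.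

**Step 13**
Reactants: 16 aldol adduct
Product: 18 (6R,8S)-13-(tert-butyldiphenylsilyloxy)-11-hydroxy-1-methoxy-1,8-epoxygermacr-4Z-en-6,12-olide (saturated cis-fused γ-lactone on C6–C7), via allylic alcohol 17 (not isolated)
Conditions: NaBH4, CeCl3·7H2O, MeOH/THF, −78 °C; then PPTS (cat.), toluene, 40 °C
Reagents that add atoms: none
Why: Luche 1,2-reduction then lactonisation, in which hydride is expected to add to C6 anti to the new C7 side chain (substrate control), giving 6R with O6 cis to C11 and to O8; the hydroxy ester then closes to the γ-lactone, and O8 cannot compete because it is tied up in the ketal.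

**Step 14**
Reactants: 18 bridged ketal hydroxy lactone
Product: 19 (6R,8S)-13-(tert-butyldiphenylsilyloxy)-8,11-dihydroxy-1-oxogermacr-4Z-en-6,12-olide (in equilibrium with its C1/O8 hemiketal)
Conditions: 1 M aq. HCl, THF, 40 °C
Reagents that add atoms: water, O
Why: Ketal hydrolysis through the bridged oxocarbenium ion should return the C1 ketone and the C8 hydroxyl without touching the lactone or the silyl ether.

**Step 15**
Reactants: 19 keto alcohol
Product: 21 8-O-[(bromomethyl)dimethylsilyl]-11-O-trimethylsilyl derivative of 19, via bromomethylsilyl ether 20 (not isolated)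
Conditions: BrCH2SiMe2Cl, imidazole, CH2Cl2, 0 °C; then N-(trimethylsilyl)imidazole, rt
Reagents that add atoms: (bromomethyl)chlorodimethylsilane, C[Si](C)(Cl)CBr; N-(trimethylsilyl)imidazole, C[Si](C)(C)n1ccnc1
Why: Silylation places the one-carbon tether on the secondary C8 hydroxyl of the open hydroxy ketone and caps the hindered C11 hydroxyl, so that no alkoxide able to take over the silicon can form in the next step.

**Step 16**
Reactants: 21 tethered keto lactone
Product: 22 cyclic siloxane with the new C10–C14 bond (six-membered ring C10–C14–SiMe2–O–C8–C9; C10 epimers)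
Conditions: KN(SiMe3)2 (1.1 equiv), THF, −78 to 0 °C
Reagents that add atoms: none
Why: Proposed new method: the potassium enolate of the C1 ketone equilibrates between C2 and C10 by proton exchange with HN(SiMe3)2, but only the C10 enolate can reach the Si–CH2–Br carbon (6-exo-tet SN2), so C-alkylation should funnel the mixture to the C10–C14 bond, while the lactone has no α-hydrogen and the silyloxy group on C8 does not leave; the closest known reactions are the alkylation of ketone enolates with (halomethyl)silanes and the silicon-tethered radical cyclisation of (bromomethyl)silyl ethers followed by Tamao oxidation.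

**Step 17**
Reactants: 22 cyclic siloxane
Product: 23 (6R,8S)-13-(tert-butyldiphenylsilyloxy)-8,11,14-trihydroxy-1-oxogermacr-4Z-en-6,12-olide
Conditions: KF, KHCO3, 30% aq. H2O2, THF/MeOH, rt
Reagents that add atoms: hydrogen peroxide, OO
Why: Tamao oxidation, in which fluoride-activated peroxide inserts oxygen into the C14–Si bond and both Si–O bonds are cleaved, giving the C14 and C8 hydroxyls and freeing the C11 hydroxyl.

**Step 18**
Reactants: 23 silyl ether triol
Product: 24 (6R,8S)-8,11,13,14-tetrahydroxy-1-oxogermacr-4Z-en-6,12-olide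
Conditions: HF·pyridine, pyridine/THF, 0 °C to rt
Reagents that add atoms: none
Why: Fluoride-mediated cleavage of the silyl ether under buffered, non-basic conditions that should not cause translactonisation to O8.

**Step 19**
Reactants: 24 tetraol
Product: 25 (6R,8S)-8,13,14-triacetoxy-11-hydroxy-1-oxogermacr-4Z-en-6,12-olide
Conditions: Ac2O, pyridine, CH2Cl2, 0 °C to rt
Reagents that add atoms: acetic anhydride, CC(=O)OC(C)=O
Why: Acetylation of the two primary and the secondary hydroxyls; the tertiary α-hydroxy lactone does not react, and pyridine drains the hemiketal through its open form.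

**Step 20**
Reactants: 25 triacetate
Product: 27 8α,13-diacetoxy-1-oxogermacra-4Z,7(11),10(14)-trien-6α,12-olide, via methylene ketone 26 (not isolated)
Conditions: DBU (1.1 equiv), CH2Cl2, 0 °C; then pyridine, SOCl2 (excess), −20 to 0 °C
Reagents that add atoms: none
Why: E1cB loss of the C14 acetate from the C10 enolate gives the α-methylene ketone while the lactone is still saturated, and the C11 chlorosulfite then undergoes pyridine-mediated E2 elimination with an antiperiplanar C7–H to the conjugated, tetrasubstituted butenolide (dehydration of a tertiary α-hydroxy lactone); the excess SOCl2 quenches DBU first, so the base-labile 13-acetoxy butenolide never meets it.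

**Step 21**
Reactants: 27 enone butenolide
Product: 28 8α,13-diacetoxy-1β-hydroxygermacra-4,7(11),10(14)-trien-6α,12-olide (1R,6R,8S; 4Z)
Conditions: (S)-2-methyl-CBS-oxazaborolidine, catecholborane, toluene, −78 °C; then MeOH, pH 7 buffer
Reagents that add atoms: none
Why: Corey–Bakshi–Shibata reduction, in which the (S)-oxazaborolidine takes the 2-substituted alkenyl flank (C10) as the large group and delivers hydride 1,2 to give 1R under reagent control, leaving butenolide and acetates intact at −78 °C.

**Compound list**
1 | 7-methoxy-2-naphthol | COc1ccc2ccc(O)cc2c1 | starting material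
2 | 7-methoxynaphthalen-2-yl trifluoromethanesulfonate | COc1ccc2ccc(OS(=O)(=O)C(F)(F)F)cc2c1 | intermediate
3 | trimethylboroxine | CB1OB(C)OB(C)O1 | starting material
4 | 2-methoxy-7-methylnaphthalene | COc1ccc2ccc(C)cc2c1 | intermediate
5 | 2-methoxy-7-methyl-1,4,5,8-tetrahydronaphthalene | COC1=CCC2=C(C1)CC(C)=CC2 | intermediate
6 | 7-methyl-3,4,5,8-tetrahydronaphthalen-2(1H)-one | O=C1CCC2=C(C1)CC(C)=CC2 | intermediate
7 | (S)-7-methyl-1,2,3,4,5,8-hexahydronaphthalen-2-ol | CC1=CCC2=C(C1)C[C@@H](O)CC2 | intermediate
8 | TBS ether of 7 (key-step precursor) | CC1=CCC2=C(C1)C[C@@H](O[Si](C)(C)C(C)(C)C)CC2 | intermediate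
9 | (8S,3Z)-8-(tert-butyldimethylsilyloxy)-4-methylcyclodec-3-ene-1,6-dione (key-step product) | O=C1C/C=C(/C)CC(=O)C[C@@H](O[Si](C)(C)C(C)(C)C)CC1 | intermediate
10 | (8S,3Z)-8-hydroxy-4-methylcyclodec-3-ene-1,6-dione (hemiketal equilibrium; not isolated) | O=C1C/C=C(/C)CC(=O)C[C@@H](O)CC1 | intermediate
11 | (8S,3Z)-1-methoxy-4-methyl-11-oxabicyclo[6.2.1]undec-3-en-6-one | CO[C@]12C/C=C(C)\CC(=O)C[C@H](CC1)O2 | intermediate
12 | (8S,4Z)-1-methoxy-4-methyl-11-oxabicyclo[6.2.1]undec-4-en-6-one | CO[C@]12CC/C(C)=C\C(=O)C[C@H](CC1)O2 | intermediate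
13 | ethyl 2-(hydroxymethyl)acrylate | C=C(CO)C(=O)OCC | starting material
14 | ethyl 2-[(tert-butyldiphenylsilyloxy)methyl]acrylate | C=C(CO[Si](c1ccccc1)(c1ccccc1)C(C)(C)C)C(=O)OCC | intermediate
15 | ethyl 3-(tert-butyldiphenylsilyloxy)-2-oxopropanoate | O=C(CO[Si](c1ccccc1)(c1ccccc1)C(C)(C)C)C(=O)OCC | intermediate
16 | C7 aldol adduct of 12 and 15 (C11 epimers) | CO[C@]12CC/C(C)=C\C(=O)[C@@H](C(O)(CO[Si](c3ccccc3)(c3ccccc3)C(C)(C)C)C(=O)OCC)[C@H](CC1)O2 | intermediate
17 | 6R allylic alcohol of 16 (not isolated) | CO[C@]12CC/C(C)=C\[C@@H](O)[C@@H](C(O)(CO[Si](c3ccccc3)(c3ccccc3)C(C)(C)C)C(=O)OCC)[C@H](CC1)O2 | intermediate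
18 | bridged ketal 11-hydroxy 6,12-olide (6R,8S) | CO[C@]12CC/C(C)=C\[C@H]3OC(=O)C(O)(CO[Si](c4ccccc4)(c4ccccc4)C(C)(C)C)[C@H]3[C@H](CC1)O2 | intermediate
19 | 13-silyloxy-8,11-dihydroxy-1-oxogermacr-4Z-en-6,12-olide | O=C1CC/C(C)=C\[C@H]2OC(=O)C(O)(CO[Si](c3ccccc3)(c3ccccc3)C(C)(C)C)[C@H]2[C@@H](O)CC1 | intermediate
20 | 8-O-(bromomethyl)dimethylsilyl ether of 19 (not isolated) | O=C1CC/C(C)=C\[C@H]2OC(=O)C(O)(CO[Si](c3ccccc3)(c3ccccc3)C(C)(C)C)[C@H]2[C@@H](O[Si](C)(C)CBr)CC1 | intermediate
21 | 11-O-trimethylsilyl ether of 20 | O=C1CC/C(C)=C\[C@H]2OC(=O)C(O[Si](C)(C)C)(CO[Si](c3ccccc3)(c3ccccc3)C(C)(C)C)[C@H]2[C@@H](O[Si](C)(C)CBr)CC1 | intermediate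
22 | cyclic siloxane C10–C14–SiMe2–O–C8 (C10 epimers) | O=C1CC/C(C)=C\[C@H]2OC(=O)C(O[Si](C)(C)C)(CO[Si](c3ccccc3)(c3ccccc3)C(C)(C)C)[C@H]2[C@@H]2CC1C[Si](C)(C)O2 | intermediate
23 | 13-silyloxy-8,11,14-trihydroxy-1-oxogermacr-4Z-en-6,12-olide | O=C1CC/C(C)=C\[C@H]2OC(=O)C(O)(CO[Si](c3ccccc3)(c3ccccc3)C(C)(C)C)[C@H]2[C@@H](O)CC1CO | intermediate
24 | 8,11,13,14-tetrahydroxy-1-oxogermacr-4Z-en-6,12-olide | O=C1CC/C(C)=C\[C@H]2OC(=O)C(O)(CO)[C@H]2[C@@H](O)CC1CO | intermediate
25 | 8,13,14-triacetoxy-11-hydroxy-1-oxogermacr-4Z-en-6,12-olide | O=C1CC/C(C)=C\[C@H]2OC(=O)C(O)(COC(C)=O)[C@H]2[C@@H](OC(C)=O)CC1COC(C)=O | intermediate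
26 | 8,13-diacetoxy-11-hydroxy-1-oxogermacra-4Z,10(14)-dien-6,12-olide (not isolated) | O=C1CC/C(C)=C\[C@H]2OC(=O)C(O)(COC(C)=O)[C@H]2[C@@H](OC(C)=O)CC1=C | intermediate
27 | 8α,13-diacetoxy-1-oxogermacra-4Z,7(11),10(14)-trien-6α,12-olide | C=C1C[C@H](OC(C)=O)C2=C(COC(C)=O)C(=O)O[C@@H]2/C=C(/C)CCC1=O | intermediate
28 | 8α,13-diacetoxy-1β-hydroxygermacra-4,7(11),10(14)-trien-6α,12-olide | C=C1C[C@H](OC(C)=O)C2=C(COC(C)=O)C(=O)O[C@@H]2/C=C(/C)CC[C@H]1O | target

**Step count**
Total: 21 steps. Longest linear sequence: 19 steps (steps 1–9 and 12–21); steps 10–11 make the aldol partner.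

**Steps most likely to fail**

Step 16 (Proposed new method). The enolate may transfer the silyl group to oxygen or be alkylated on oxygen, or proton exchange may be too slow to drain the C2 enolate, so the C10–C14 bond does not form. The fallback uses known reactions and sets out from 19. Acid-catalysed cyclodehydration of its hemiketal (CSA cat., benzene, reflux, water removal) should give the bridged 2,3-dihydrofuran with the endocyclic C1=C10 enol ether F1. Lewis-acid hydroxymethylation of this enol ether with aqueous formaldehyde and Yb(OTf)3 in THF, followed by hydration of the oxocarbenium ion, then places CH2OH on C10 and returns to the route at 23.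

Step 13. Facial selectivity of hydride addition to C6 may be poor or reversed, which would give the 6-epi series. The fallback sets out from 16. If the same Luche reduction gives the 6S allylic alcohol F2, the ester is saponified (LiOH, THF/H2O) to the hydroxy acid F3, and Mitsunobu lactonisation (PPh3, DIAD, THF) closes the lactone by SN2 attack of the carboxylate on C6 with inversion, coming back to the route at 18.

Step 20. The E2 elimination needs a C7–H antiperiplanar to the C11 oxygen, which only one C11 epimer offers. Loss of a C13 hydrogen (enol acetate) or chloride substitution may also compete. The fallback does not depend on the C11 configuration; it sets out from 24.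
- Periodate cleavage of the 11,13-glycol (NaIO4, THF/H2O) removes C13 and gives the α-keto lactone as its enol, 11-hydroxy butenolide F4.
- PhNTf2/Et3N converts the enol into the enol triflate F5.
- Ac2O/pyridine gives the 8,14-diacetate F6, and DBU at 0 °C eliminates the C14 acetate to the methylene ketone F7.
- Stille coupling with Bu3SnCH2OH (Pd(PPh3)4, LiCl, dioxane, 80 °C) reinstalls C13 as the 13-hydroxymethyl butenolide F8.
- Ac2O/pyridine returns to the route at 27.

**Further compounds**
F1 | step 16 | bridged 2,3-dihydrofuran (C1=C10 enol ether, O8 on C1) of 19 | O1C2=CC[C@H]1[C@H]1[C@H](OC(=O)C1(O)CO[Si](c3ccccc3)(c3ccccc3)C(C)(C)C)\C=C(C)/CC2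
F2 | step 13 | 6S allylic alcohol (C6 epimer of 17) | CO[C@]12CC/C(C)=C\[C@H](O)[C@@H](C(O)(CO[Si](c3ccccc3)(c3ccccc3)C(C)(C)C)C(=O)OCC)[C@H](CC1)O2
F3 | step 13 | 6S hydroxy acid from F2 | CO[C@]12CC/C(C)=C\[C@H](O)[C@@H](C(O)(CO[Si](c3ccccc3)(c3ccccc3)C(C)(C)C)C(=O)O)[C@H](CC1)O2
F4 | step 20 | 8,11,14-trihydroxy-13-nor-1-oxogermacra-4Z,7(11)-dien-6,12-olide (enol of the α-keto lactone) | O=C1CC/C(C)=C\[C@H]2OC(=O)C(O)=C2[C@@H](O)CC1CO
F5 | step 20 | 11-triflyloxy butenolide from F4 | O=C1CC/C(C)=C\[C@H]2OC(=O)C(OS(=O)(=O)C(F)(F)F)=C2[C@@H](O)CC1CO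
F6 | step 20 | 8,14-diacetate of F5 | O=C1CC/C(C)=C\[C@H]2OC(=O)C(OS(=O)(=O)C(F)(F)F)=C2[C@@H](OC(C)=O)CC1COC(C)=O
F7 | step 20 | 8-acetoxy-11-triflyloxy-10(14)-en-1-one butenolide | O=C1CC/C(C)=C\[C@H]2OC(=O)C(OS(=O)(=O)C(F)(F)F)=C2[C@@H](OC(C)=O)CC1=C
F8 | step 20 | 8-acetoxy-13-hydroxy-1-oxogermacra-4Z,7(11),10(14)-trien-6,12-olide | O=C1CC/C(C)=C\[C@H]2OC(=O)C(CO)=C2[C@@H](OC(C)=O)CC1=C
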